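**Remarks on the chemistry**

- Numbering: chroman numbering is used for the target and all intermediates (O1, C2, C3, C4, C4a, C5–C8, C8a). Ring A is the phenol ring, ring B the pyran ring.
- Descriptor check: at C4 the ring-A carbon (flanked by two oxygen-bearing carbons) outranks the naphthyl carbon, which outranks C3. C4 is therefore S in 8, 9, 10, 11 and 12 alike, and (2S,4S) is the 2,4-cis chroman.
- Protecting groups: the two ring-A oxygens pass through the photochemical step as acetates. Ethers with benzylic or acetal C–H bonds would compete with the aldehyde as hydrogen donors toward excited decatungstate. Acetates have no hydridic C–H bond, are small, make the aryl bromide less electron-rich, and come off with mild base without hydrogenation.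
- Assumption: the sense of induction of the nickel–bis(imidazoline) catalyst cannot be predicted with confidence for this substrate, so the ligand antipode that leads to (S)-8 is the one to be used. It is written L* below: a C2-symmetric N-aryl 4,4'-dialkyl-4,4',5,5'-tetrahydro-2,2'-biimidazole, for example the N-(3,5-di-tert-butylphenyl) 4,4'-diisopropyl member, accessible in either antipode from the enantiomeric valinols.

## Structural features

The target is a 2,4-disubstituted chroman: pyran ring B (O1, C2, C3, C4) is fused to phenol ring A, which carries a free hydroxyl at C5. C2 bears a methyl group and C4 a 4,5-dimethoxynaphthalen-1-yl group attached through a single C–C bond. The two stereocenters, C2 (S) and C4 (S), are not adjacent; they are separated by the C3 methylene and stand cis on ring B. C4 is a doubly benzylic methine, and its ring-A partner C4a lies between two oxygen-bearing carbons (C5 and C8a). This is the 2-position of a resorcinol, the most shielded site and one that electrophilic substitution does not reach. Fragile elements are the very electron-rich peri-dimethoxynaphthalene (oxidants, electrophiles, single-electron oxidation), the free phenol, and the C4–naphthyl bond. Strong acid can ionise that bond by ipso protonation para to a methoxy group with departure of an ortho-hydroxybenzyl cation, which would racemise C4. The real difficulty is the absolute configuration of the congested diaryl methine C4 together with attachment of ring A through its hindered carbon. C2 is comparatively easy, because hydride delivery to a C2 oxocarbenium ion anti to the C4 aryl group gives the cis isomer. The key step uses the fact that C4 is a naphthalene benzylic carbon flanked by ring A (bond C4–C4a) and by the chain C3–C2(=O)–CH3. The two carbons of a vinyl group on the naphthalene become C4 and C3, an acetyl unit becomes C2 with its methyl, and ring A arrives as an aryl halide whose halogen marks C4a.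

## Logic of the disconnections

12 to 10: the C2–H bond is cut, so that 12 arises by hydride delivery to the cation 11 formed from 10 by loss of the C2 hydroxyl. C2 is the easier stereocenter and can be derived from the existing one at C4. This removes one stereocenter and raises C2 to the carbonyl oxidation level. The forward step must add hydride anti to the naphthyl group and use acid mild and cold enough to leave the C4–naphthyl bond intact.

10 to 8: the O1–C2 bond and the two O–acyl bonds are cut, since 10 is the ring-closed form of 9 and 9 is 8 without its acetyl groups. Ring B is opened to an acyclic ketone in which C4 is the only stereocenter. The forward ester cleavage must avoid conditions that epimerise C4 or oxidise the liberated electron-rich diphenol.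

8 to 4, 6 and 7: the bonds C2–C3 and C4–C4a are cut together. C4 is benzylic to the naphthalene and beta to the ketone, so C3 and C4 map onto the vinyl group of 4, C2 and its methyl onto 7, and ring A onto 6, whose bromine fixes attachment between the two oxygens. The skeleton falls into three fragments of 14, 10 and 2 carbons, and the stereocenter forms in the same event. The forward step demands that radical addition to 4 precedes capture by nickel, that hydrogen abstraction occurs only at 7, that a crowded aryl–nickel centre accepts a secondary radical, and that the ligand selects one face.

4 to 3 and 3 to 1: the C=C bond of 4 is cut (carbonyl olefination), then the ring–CHO bond of 3 (electrophilic formylation). 1 is commercial and reacts at the position para to a methoxy group, which is the position needed. The demands are regioselective monosubstitution of 1 and a basic olefination with gentle isolation of the acid-sensitive 4.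

6 to 5: the two O–acyl bonds are cut. 5 is commercial and already carries the bromine at the correct carbon. The only demand is complete diacylation.

## Other disconnections considered

Alternative 1: The cut runs through ring B at C3–C4 and O1–C2 and leads back to the diaryl carbinol A1 (ring A and the naphthalene on one carbinol carbon, both phenols free) and 2-methoxypropene A3. In the forward direction a chiral BINOL-derived phosphoric acid would dehydrate A1 to the ortho-quinone methide A2, bind it by hydrogen bonding and steer a hetero-Diels–Alder addition of A3. This would give the cyclic ketal A4 with ring B closed and C4 set; silane reduction of A4 would then set C2 as in step 6.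
- In its favour: it is metal-free and makes ring B and C4 in one step. The electron-rich enol ether and the electron-poor quinone methide are polarity-matched, which is better than step 4, where a nucleophilic acyl radical meets an electron-rich alkene. The two ring-A hydroxyls are equivalent, so no regiochemical question arises. The crowded C4–C4a bond would come from a simple carbonyl addition (3 plus a 2-metallated resorcinol ether) and not from a reaction at a metal centre; here the alternative is the better.
- Against it: the methide carbon of A2 carries a strongly donating dimethoxynaphthyl group, so A1 should ionise under very weak acid even without the chiral catalyst. That opens a racemic background channel and gives a loosely bound, less electrophilic diene. A1 is hard to obtain with free phenols next to so labile a carbinol, since it can self-condense through the nucleophilic naphthalene or resorcinol positions. A3 hydrolyses and forms mixed ketals with phenols under the same acid.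
- Comparison: both plans end in the same C2 reduction, so C2 control is equal, and step economy is equal at about six steps. The alternative is more convergent in its key step (one ring closed against none). The chosen plan has the advantage that no C–C bond forms without the chiral nickel catalyst, and that its intermediates before step 5 are robust.

Alternative 2: The cut is C4–C4a, made inside a five-membered ring. The target is traced to the dihydrocoumarin A7, this to the indanone A6 by removal of the ring oxygen, and A6 to the 2'-bromochalcone A5. In the forward direction Pd(OAc)2 with a chiral biaryl bisphosphine and sodium formate would bring about the cyclisation. Zerovalent palladium inserts into the C–Br bond of A5, the aryl–palladium species adds across the enone (formally 5-endo-trig), and formate reduces the resulting palladium enolate to A6. A Baeyer–Villiger oxidation with aryl migration would give A7. MeLi addition, silane reduction and debenzylation would follow.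
- In its favour: enantioselective reductive Heck cyclisation of 2'-halochalcones to 3-arylindanones is an established reaction class, so C4 would rest on closer precedent than in step 4; on this point the alternative is the better. The hindered bond forms intramolecularly, and A5 is assembled by an aldol condensation with 3.
- Against it: oxygen insertion into an indanone needs a peracid, usually with strong acid, in the presence of a dimethoxynaphthalene that such reagents oxidise. The migrating ring-A carbon has its ether meta and gets no assistance, so methylene migration may compete. MeLi can add twice to A7. The acetophenone half of A5 is not commercial.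
- Comparison: the alternative sets C4 in a carbocycle and then spends three steps on ring surgery. Its mechanism is two-electron organopalladium chemistry with better-understood enantiocontrol than a radical relay. Its step economy is clearly worse, about ten steps against six. The C2-setting reduction is the same in both.

Alternative 3: C3 is excised by cutting C2–C3 and C3–C4, which leads back to the benzofuran A8 in which the future C2 and C4 are directly bonded. In the forward direction chlorocarbene from CH2Cl2 and MeLi would cyclopropanate the furan double bond. AgBF4 would abstract chloride, and the cyclopropyl cation would open to the aromatic chromenylium salt A9 with the carbene carbon as C3.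
- In its favour: the skeleton comes from flat, robust heteroaryl chemistry (A8 by cross-coupling of a 3-halobenzofuran with a naphthylboronic acid) with no congested sp3 coupling; in this respect the alternative is the better. Hydrogenation of a planar cation from one face would give the cis relationship by default, which is equal to or simpler than the substrate control of step 6.
- Against it: the key step creates no stereocenter. Both C2 and C4 would depend on a later enantioselective reduction of A9, for which a donor-stabilised 4-aryl-2-alkyl chromenylium ion offers no reliable model. The carbene can also attack the electron-rich naphthalene, the furan double bond is tetrasubstituted and shielded, and hydride can add at C2 or C4.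
- Comparison: the chosen plan sets C4 in the bond-forming event and C2 by substrate control, whereas the alternative postpones all stereochemistry to an unproven step. Its closed-shell chemistry is operationally simple but less tolerant of the electron-rich arene. Step economy is equal or slightly worse (about four steps to A8, then three more).

Key step: step 4

## Route

Step 1
Reactants: 1 1,8-dimethoxynaphthalene
Product: 3 4,5-dimethoxy-1-naphthaldehyde, via aryl iminium dichlorophosphate 2 (not isolated)
Conditions: POCl3 (1.3 equiv), DMF (3 equiv), toluene, 0 → 90 °C; then aq NaOH, 0 °C → rt
Reagents that add atoms: N,N-dimethylformamide, CN(C)C=O; water, O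
Why: Vilsmeier–Haack formylation; the chloroiminium ion attacks the position para to a methoxy group (the ortho positions are less reactive), the iminium substituent deactivates the ring against a second attack, and aqueous base hydrolyses 2 to the aldehyde.

Step 2
Reactants: 3 4,5-dimethoxy-1-naphthaldehyde
Product: 4 4,5-dimethoxy-1-vinylnaphthalene
Conditions: Ph3PCH3Br (1.3 equiv), KOtBu (1.25 equiv), THF, 0 °C → rt; filtration through base-washed silica, storage cold with BHT
Reagents that add atoms: methyltriphenylphosphonium bromide, C[P+](c1ccccc1)(c1ccccc1)c1ccccc1.[Br-]
Why: Wittig methylenation with the non-stabilised ylide; the basic medium spares the acid-sensitive electron-rich vinylarene.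

Step 3
Reactants: 5 2-bromoresorcinol
Product: 6 2-bromo-1,3-phenylene diacetate
Conditions: Ac2O (2.5 equiv), Et3N (3 equiv), DMAP (5 mol%), CH2Cl2, 0 °C → rt
Reagents that add atoms: acetic anhydride, CC(=O)OC(C)=O
Why: DMAP-catalysed O-acylation of both phenols; the aryl bromide is untouched.

Step 4
Reactants: 4 4,5-dimethoxy-1-vinylnaphthalene (1.5 equiv); 6 2-bromo-1,3-phenylene diacetate (1.0 equiv); 7 acetaldehyde (3 equiv, added cold)
Product: 8 (S)-2-[1-(4,5-dimethoxynaphthalen-1-yl)-3-oxobutyl]-1,3-phenylene diacetate
Conditions: (Bu4N)4[W10O32] (2 mol%), NiBr2(dme) (10 mol%), L* (12 mol%), K2HPO4 (2 equiv), acetone/MeCN 1:1, 390 nm LEDs, 10 °C, sealed tube, Ar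
Reagents that add atoms: none
Why: Proposed new method: excited decatungstate abstracts the formyl hydrogen of 7, the acetyl radical adds to the terminal alkene carbon of 4 (C2–C3) to give a naphthylic radical at the future C4, and this radical is captured by the aryl–nickel bromide complex formed from 6 and zerovalent nickel, whereupon the trivalent aryl(alkyl)nickel species reductively eliminates the C4–C4a bond; the reduced polyoxotungstate returns monovalent nickel to the zerovalent state and K2HPO4 takes up HBr. The closest known reaction types are the decatungstate/nickel three-component acyl-arylation of alkenes with aldehydes and aryl bromides and the bis(imidazoline)–nickel enantioselective three-component alkyl-arylation of vinylarenes; their merger on an electron-rich vinylnaphthalene with an aryl bromide carrying two ortho oxygen substituents has not been shown. No ring is closed. The one new stereocenter, C4, is controlled by the chiral bis(imidazoline) on nickel: radical capture is reversible, so the planar radical is funnelled through the faster reductive elimination of one diastereomeric trivalent complex, and the ligand antipode is chosen to give S. Regiochemistry does not rest on polar matching (a nucleophilic acyl radical meets an electron-rich alkene) but on formation of the delocalised naphthylic radical, and since only nickel carries the aryl group the arene can arrive only at C4. Chemoselectivity requires hydrogen abstraction at the aldehyde alone, which the acetates of 6 secure because they offer no hydridic C–H bond, and addition of the acetyl radical to 4 faster than its direct capture by nickel, which the excess of 4 and the crowded aryl–nickel centre should favour. Acetates also make 6 less electron-rich and leaner at the ortho positions than alkyl ethers, which should ease oxidative addition and reductive elimination.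

Step 5
Reactants: 8 (S)-2-[1-(4,5-dimethoxynaphthalen-1-yl)-3-oxobutyl]-1,3-phenylene diacetate
Product: 10 (4S)-4-(4,5-dimethoxynaphthalen-1-yl)-2-methylchromane-2,5-diol (both C2 epimers), via open diphenol ketone 9 (not isolated)
Conditions: K2CO3 (0.3 equiv), degassed MeOH, 0 °C → rt, Ar; then aq NH4Cl
Reagents that add atoms: none
Why: base-catalysed methanolysis of the two aryl acetates (transesterification); one liberated phenol adds to the ketone (6-exo-trig) to give the six-membered hemiketal, and C4 carries no acidic hydrogen under these conditions.

Step 6
Reactants: 10 (4S)-4-(4,5-dimethoxynaphthalen-1-yl)-2-methylchromane-2,5-diol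
Product: 12 Cladonaphchrom B, (2S,4S)-4-(4,5-dimethoxynaphthalen-1-yl)-2-methylchroman-5-ol, via oxocarbenium ion 11 (not isolated)
Conditions: Et3SiH (5 equiv), BF3·OEt2 (2.5 equiv), CH2Cl2, −78 → −30 °C; then aq NaHCO3
Reagents that add atoms: none
Why: ionic hydrogenation of a hemiketal; BF3 ionises the C2 hydroxyl to 11 and the silane delivers hydride anti to the C4 naphthyl group (held pseudoaxial by strain against the C5 hydroxyl), so the methyl group ends cis to the naphthyl group and C2 is S. The low temperature is chosen to keep the C4–naphthyl bond from ionising.

## Compound list

1 | 1,8-dimethoxynaphthalene | COc1cccc2cccc(OC)c12 | starting material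
2 | N-[(4,5-dimethoxynaphthalen-1-yl)methylidene]-N-methylmethanaminium dichlorophosphate (not isolated) | COc1cccc2c(C=[N+](C)C)ccc(OC)c12.[O-]P(=O)(Cl)Cl | intermediate
3 | 4,5-dimethoxy-1-naphthaldehyde | COc1cccc2c(C=O)ccc(OC)c12 | intermediate
4 | 4,5-dimethoxy-1-vinylnaphthalene | COc1cccc2c(C=C)ccc(OC)c12 | intermediate
5 | 2-bromoresorcinol (2-bromobenzene-1,3-diol) | Oc1cccc(O)c1Br | starting material
6 | 2-bromo-1,3-phenylene diacetate | CC(=O)Oc1cccc(OC(C)=O)c1Br | intermediate
7 | acetaldehyde | CC=O | starting material
8 | (S)-2-[1-(4,5-dimethoxynaphthalen-1-yl)-3-oxobutyl]-1,3-phenylene diacetate | COc1cccc2c([C@H](CC(C)=O)c3c(OC(C)=O)cccc3OC(C)=O)ccc(OC)c12 | intermediate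
9 | (S)-4-(2,6-dihydroxyphenyl)-4-(4,5-dimethoxynaphthalen-1-yl)butan-2-one (not isolated) | COc1cccc2c([C@H](CC(C)=O)c3c(O)cccc3O)ccc(OC)c12 | intermediate
10 | (4S)-4-(4,5-dimethoxynaphthalen-1-yl)-2-methylchromane-2,5-diol (both C2 epimers) | COc1cccc2c([C@@H]3CC(C)(O)Oc4cccc(O)c43)ccc(OC)c12 | intermediate
11 | (4S)-4-(4,5-dimethoxynaphthalen-1-yl)-5-hydroxy-2-methyl-3,4-dihydrochromenylium hydroxytrifluoroborate (not isolated) | COc1cccc2c([C@@H]3CC(C)=[O+]c4cccc(O)c43)ccc(OC)c12.O[B-](F)(F)F | intermediate
12 | Cladonaphchrom B, (2S,4S)-4-(4,5-dimethoxynaphthalen-1-yl)-2-methylchroman-5-ol | COc1cccc2c([C@@H]3C[C@H](C)Oc4cccc(O)c43)ccc(OC)c12 | target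

## Step count and least certain steps

Total: 6 steps. Longest linear sequence: 5 steps (1 → 3 → 4 → 8 → 10 → 12); step 3 is a one-step side branch.

**Step 4 (key step, proposed new method).** Several processes could defeat it.
- The crowded aryl–nickel complex (two ortho substituents, partner a secondary radical next to a peri-substituted naphthalene) may fail to capture the radical or to eliminate reductively. The radical would then be diverted to dimerisation or to hydrogen-atom reduction (hydroacylation only).
- The acetyl radical may be captured by nickel before it adds to the alkene, giving two-component acylation.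
- Excited decatungstate may be quenched by electron transfer from the dimethoxynaphthalene, or may abstract the doubly benzylic C4–H of the product and erode its configuration.
- A ligand developed for unhindered aryl halides may discriminate the faces poorly.

The fallback uses known auxiliary-controlled conjugate addition. It sets out from 3 and 5 and comes back at 10. Knoevenagel–Doebner condensation of 3 with malonic acid (pyridine, piperidine, 90 °C) should give (E)-3-(4,5-dimethoxynaphthalen-1-yl)acrylic acid F1. Its pivaloyl mixed anhydride (PivCl, Et3N, LiCl, THF) acylates (S)-4-phenyloxazolidin-2-one to give (S)-3-[(E)-3-(4,5-dimethoxynaphthalen-1-yl)acryloyl]-4-phenyloxazolidin-2-one F2. In parallel 5 is benzylated (BnBr, K2CO3, DMF) to 2-bromo-1,3-bis(benzyloxy)benzene F3. Its Grignard reagent (Mg, THF) is added with CuBr·SMe2 at −40 °C to F2. In the magnesium-chelated s-cis imide the aryl group should enter anti to the 4-phenyl group, giving (S)-3-[(S)-3-[2,6-bis(benzyloxy)phenyl]-3-(4,5-dimethoxynaphthalen-1-yl)propanoyl]-4-phenyloxazolidin-2-one F4. Me(MeO)NH·HCl with AlMe3 converts F4 into (S)-3-[2,6-bis(benzyloxy)phenyl]-3-(4,5-dimethoxynaphthalen-1-yl)-N-methoxy-N-methylpropanamide F5. MeMgBr then gives (S)-4-[2,6-bis(benzyloxy)phenyl]-4-(4,5-dimethoxynaphthalen-1-yl)butan-2-one F6. Hydrogenolysis (H2, Pd/C, EtOAc) removes both benzyl groups and the diphenol closes to 10. This costs seven operations but every reaction type is established.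

**Step 6.** Facial selectivity of hydride delivery to 11 may be poor if the C4 aryl group does not hold the pseudoaxial position. Acid may also promote heterolysis of the C4–naphthyl bond (retro-Friedel–Crafts through a quinone-methide-like cation), with loss of configuration at C4. The fallback sets out from 10 and comes back at 12. Dehydration with PPTS (toluene, 4 Å sieves, 60 °C) gives (S)-4-(4,5-dimethoxynaphthalen-1-yl)-2-methyl-4H-chromen-5-ol F7. Hydrogenation over Pd/C (H2, EtOAc) should add hydrogen to the enol ether from the face opposite the naphthyl group, giving the cis chroman without any strong Lewis acid.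

**Step 5.** The electron-rich phenoxide may be oxidised by traces of air. A base-triggered retro-Michael fragmentation through the phenoxide would erode configuration at C4. The fallback sets out from 8 and comes back at 12. Acid-catalysed methanolysis and ketalisation (AcCl in MeOH as a source of HCl, rt) gives (4S)-4-(4,5-dimethoxynaphthalen-1-yl)-2-methoxy-2-methylchroman-5-ol F8 as a C2 mixture. F8 is reduced under the conditions of step 6 through the same cation 11, so no basic medium is involved.

**Step 2.** Olefination of the donor-deactivated, peri-flanked aldehyde may be sluggish. The electron-rich vinylarene may oligomerise (acid- or radical-induced) during the chromatographic removal of Ph3PO. The fallback sets out from 1 and comes back at 4. Bromination with NBS (MeCN, 0 °C) should occur para to a methoxy group to give 4-bromo-1,8-dimethoxynaphthalene F9. Suzuki–Miyaura coupling with potassium vinyltrifluoroborate (PdCl2(dppf), Cs2CO3, THF/H2O, 70 °C) installs the vinyl group. The by-products are water-soluble, so 4 needs only a short filtration.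

## Further compounds

F1 | step 4 | (E)-3-(4,5-dimethoxynaphthalen-1-yl)acrylic acid | COc1cccc2c(/C=C/C(=O)O)ccc(OC)c12
F2 | step 4 | (S)-3-[(E)-3-(4,5-dimethoxynaphthalen-1-yl)acryloyl]-4-phenyloxazolidin-2-one | COc1cccc2c(/C=C/C(=O)N3C(=O)OC[C@@H]3c3ccccc3)ccc(OC)c12
F3 | step 4 | 2-bromo-1,3-bis(benzyloxy)benzene | Brc1c(OCc2ccccc2)cccc1OCc1ccccc1
F4 | step 4 | (S)-3-[(S)-3-[2,6-bis(benzyloxy)phenyl]-3-(4,5-dimethoxynaphthalen-1-yl)propanoyl]-4-phenyloxazolidin-2-one | COc1cccc2c([C@H](CC(=O)N3C(=O)OC[C@@H]3c3ccccc3)c3c(OCc4ccccc4)cccc3OCc3ccccc3)ccc(OC)c12
F5 | step 4 | (S)-3-[2,6-bis(benzyloxy)phenyl]-3-(4,5-dimethoxynaphthalen-1-yl)-N-methoxy-N-methylpropanamide | COc1cccc2c([C@H](CC(=O)N(C)OC)c3c(OCc4ccccc4)cccc3OCc3ccccc3)ccc(OC)c12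
F6 | step 4 | (S)-4-[2,6-bis(benzyloxy)phenyl]-4-(4,5-dimethoxynaphthalen-1-yl)butan-2-one | COc1cccc2c([C@H](CC(C)=O)c3c(OCc4ccccc4)cccc3OCc3ccccc3)ccc(OC)c12
F7 | step 6 | (S)-4-(4,5-dimethoxynaphthalen-1-yl)-2-methyl-4H-chromen-5-ol | COc1cccc2c([C@@H]3C=C(C)Oc4cccc(O)c43)ccc(OC)c12
F8 | step 5 | (4S)-4-(4,5-dimethoxynaphthalen-1-yl)-2-methoxy-2-methylchroman-5-ol (both C2 epimers) | COc1cccc2c([C@@H]3CC(C)(OC)Oc4cccc(O)c43)ccc(OC)c12
F9 | step 2 | 4-bromo-1,8-dimethoxynaphthalene | COc1cccc2c(Br)ccc(OC)c12
A1 | alternative 1 | 2-[(4,5-dimethoxynaphthalen-1-yl)(hydroxy)methyl]benzene-1,3-diol | COc1cccc2c(C(O)c3c(O)cccc3O)ccc(OC)c12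
A2 | alternative 1 | 6-[(4,5-dimethoxynaphthalen-1-yl)methylidene]-5-hydroxycyclohexa-2,4-dien-1-one | COc1cccc2c(C=C3C(=O)C=CC=C3O)ccc(OC)c12
A3 | alternative 1 | 2-methoxypropene | COC(C)=C
A4 | alternative 1 | (2S,4S)-4-(4,5-dimethoxynaphthalen-1-yl)-2-methoxy-2-methylchroman-5-ol | COc1cccc2c([C@@H]3C[C@@](C)(OC)Oc4cccc(O)c43)ccc(OC)c12
A5 | alternative 2 | (E)-1-[3-(benzyloxy)-2-bromophenyl]-3-(4,5-dimethoxynaphthalen-1-yl)prop-2-en-1-one | COc1cccc2c(/C=C/C(=O)c3cccc(OCc4ccccc4)c3Br)ccc(OC)c12
A6 | alternative 2 | (S)-4-(benzyloxy)-3-(4,5-dimethoxynaphthalen-1-yl)-2,3-dihydro-1H-inden-1-one | COc1cccc2c([C@@H]3CC(=O)c4cccc(OCc5ccccc5)c43)ccc(OC)c12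
A7 | alternative 2 | (S)-5-(benzyloxy)-4-(4,5-dimethoxynaphthalen-1-yl)chroman-2-one | COc1cccc2c([C@@H]3CC(=O)Oc4cccc(OCc5ccccc5)c43)ccc(OC)c12
A8 | alternative 3 | 4-(benzyloxy)-3-(4,5-dimethoxynaphthalen-1-yl)-2-methylbenzofuran | COc1cccc2c(-c3c(C)oc4cccc(OCc5ccccc5)c34)ccc(OC)c12
A9 | alternative 3 | 5-(benzyloxy)-4-(4,5-dimethoxynaphthalen-1-yl)-2-methylchromenylium tetrafluoroborate | COc1cccc2c(-c3cc(C)[o+]c4cccc(OCc5ccccc5)c34)ccc(OC)c12.F[B-](F)(F)F
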